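The data were computed for substances that don't exist; the scatter is artificial.

The ratio I carried through these set-ups was over-reaction product gained per hour to target in hand.

| flask | starting material | protic impurity | remark | time |
|---|---|---|---|---|
| red | 0.10 M | 5 mM | run made earlier |  |
| grey | 0.10 M | 3.4 mM | run made earlier |  |
| ochre | 0.10 M | 7.5 mM | run made earlier |  |
| Thursday's | 0.10 M (fed, over 16.0 h) | 5.00 mM | a stirred flask in which starting material is dosed at a steady rate over 16.0 h without added volume, worked up at 20 h | 20 h |
| Tuesday's | 0.10 M | 5.00 mM | everything together in a closed stirred flask, run for 20 h | 20 h |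
| Monday's | 0.10 M | 5.00 mM | one stirred flow tank at steady state, fed with the mixture as stated, mean residence time 20 h |  |
| Friday's | 0.10 M | 5.00 mM | plug flow through a tube for 20 h, no back-mixing | 20 h |

| run | time / h | target / % | isomer of the product / % | over-reaction product / % |
|---|---|---|---|---|
| red | 1.50 | 23.3 | 8.7 | 1.8 |
| red | 4.00 | 43.0 | 20.0 | 10.1 |
| red | 8.00 | 37.1 | 19.6 | 26.6 |
| red | 20.0 | 18.2 | 14.6 | 57.7 |
| grey | 1.00 | 15.9 | 5.8 | 0.3 |
| grey | 2.00 | 31.2 | 11.5 | 2.1 |
| grey | 5.00 | 42.2 | 22.2 | 16.0 |
| grey | 12.0 | 28.8 | 20.1 | 40.8 |
| ochre | 3.00 | 38.8 | 16.5 | 6.1 |
| ochre | 6.00 | 39.5 | 21.0 | 19.2 |
| ochre | 10.0 | 32.8 | 19.7 | 32.2 |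
| ochre | 12.0 | 26.8 | 20.1 | 38.4 |

(each reading ± 1 percentage point)

- the stated concentrations are those of everything mixed, before any reaction; amounts are the same in each set-up
- the feed brings no volume worth counting
- the earlier runs were made in a closed, stirred flask

1. the set-up with the highest share of target in all that became target or isomer of the product or over-reaction product, at the outlet or at the end ("none" if the first two lie within 2 percentage points) (Thursday's / Tuesday's / Monday's / Friday's / none)
2. share of target in all that became target or isomer of the product or over-reaction product, at the outlet or at the end, Thursday's
3. share of target in all that became target or isomer of the product or over-reaction product, at the outlet or at the end, Tuesday's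
4. share of target in all that became target or isomer of the product or over-reaction product, at the outlet or at the end, Monday's
5. share of target in all that became target or isomer of the product or over-reaction product, at the outlet or at the end, Friday's

In the red run this ratio read 0.103 /h between 4.00 h and 8.00 h, and 0.0977 /h between 8.00 h and 20.0 h. Within the scatter, I took it as one first-order constant for the loss of target. The supply in the red run did slow: target plus over-reaction product gained 0.167 /h of the charge up to the first reading, but 0.0102 /h between the last two, a fall by a factor of 16.4. At 8.00 h the loss in the red run already ran at 0.0362 /h, faster than that late gain, and target read 37.1% there and 18.2% at 20.0 h. Tuesday's repeats the red run, and I expected the same of Friday's plug flow, where every portion has the same age: 20.1%.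

Monday's tank and Thursday's dosing hold material of different ages. I defined the exposure as the loss constant times the mean age of the material, which is 1.95 for Monday's tank (the Damköhler number). The first red reading gives a split of 0.728 towards target, so I reckoned the share as split/(1 + exposure), or 24.7% for Monday's. Thursday's mean age is 12.0 h, its exposure 1.17, and the same rough rule gave 33.5%, my best.

The forecast also chose Thursday's, at 36% against my 33.5%, with Monday's 28.5% against my 24.7% and the other two 20.1%, saying that “the late-formed target survives”.

Thursday's gave 34.8%, ahead of Monday's 27.7%, while Tuesday's and Friday's gave 20.1% and 20.1%.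

    starting material → intermediate (k = 0.600 /h)
    intermediate ⇌ target (K = 4.80, k = 1.10 /h)
    intermediate ⇌ isomer of the product (K = 2.30, k = 0.390 /h)
    target → over-reaction product (k = 0.100 /h)
    starting material + protic impurity → quenched substrate (k = 300 /M/h)

Isomer of the product stood at 19.4% of the charge at the end of Thursday's and 13.6% at Monday's outlet. Multiplied back by one plus its exposure, Thursday's share gives a split of 0.755, and Monday's gives 0.818, against the 0.728 from the first red reading.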